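(The runs are calculated from invented constants; scatter was added.)

Start from the amounts: this flask holds Z at 11 mM with L at 11 µM under E held at 0.71 mM, so its charge of Z lies between those of the red and violet runs at the same L, and those two runs can be read for it.

| setting | red | violet | amber | flask |
|---|---|---|---|---|
| Z | 7.4 mM | 16 mM | 11 mM | 11 mM |
| E | 0.71 mM (held) | 0.71 mM (held) | 0.71 mM (held) | 0.71 mM (held) |
| L | 11 µM | 11 µM | 5.5 µM | 11 µM |
| remark | run made earlier | run made earlier | run made earlier |  |
| time |  |  |  | 15 d |

| run | time / d | J / % | Z / % |
|---|---|---|---|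
| red | 0.333 | 44 | 54 |
| red | 0.833 | 78 | 17 |
| red | 2.50 | 76 | 1 |
| red | 6.00 | 54 | 2 |
| red | 15.0 | 43 | 0 |
| violet | 0.333 | 41 | 62 |
| violet | 0.833 | 74 | 25 |
| violet | 2.50 | 76 | 3 |
| violet | 6.00 | 51 | 3 |
| violet | 15.0 | 41 | 1 |
| amber | 0.333 | 25 | 72 |
| amber | 0.833 | 55 | 42 |
| amber | 2.50 | 76 | 6 |
| amber | 6.00 | 61 | 1 |
| amber | 15.0 | 40 | 1 |

(each reading ± 2 percentage points)

- the best time, 15 d at the latest, for J
- the amount of J, in percent of the Z charged, at that time
- the first time at which J reaches 41%, in the same percent, in d

- at the start none of E is in solution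

Draw the curve of J in this flask, as a reckoning of your own. For the start, take the mean of the red and violet readings at 0.333 d; a straight chord through it reaches 41% at 0.321 d. For the fall of Z, take the first two readings, which give red and violet a mean pseudo-first-order constant k of 2.06 /d; amber, with half the L, reads 1.08 /d, about half of that, so scale k with L. For the level J runs into, take the mean of the last readings, f = 41.3%, and from the red and violet means between 2.50 d and 6.00 d read the constant r of the approach to it, 0.324 /d. Now let the making of J, k·Z, meet its loss, r·(J − f·R), with R the share of Z reacted: they meet at 1.33 d, the crossing time t×, where this reckoning puts the top of the curve, with Z at 6.39% and J at 79.4%.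

The forecast, made from the same runs, gives 0.32 d for the first time, 1.4 d for the best time and 82% for the amount, and holds that “Any E-dissolution lag looks small”; its peak stands 2.6 percentage points above the reckoned one.

    E ⇌ Q, rate k1*(csat - [Q]) (kL = 2.90 /h)
    Z + Q + L → L + J (k = 1.40 × 10⁷ /M²/h)
    Q → G (k = 0.0690 /h)
    J ⇌ D (K = 1.40, k = 0.00670 /h)

The flask reaches 41% at 0.317 d and peaks at 1.42 d with 82.4%, as forecast, against 1.33 d and 79.4% from the crossing; at that peak the dissolved gas Q stands at 0.675 mM of 0.71 mM. Carry the crossing to the neighbouring flask with L at 6.60 µM: k scales to 1.24 /d, the crossing reckons out at 1.92 d, later than the 1.33 d reckoned for the first flask, and the reckoned peak is 72.8%, while that neighbouring flask reaches 76.9%.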